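## Structural features

The target is a 2-hydroxy-5-(3-methylbutylamino)-1,4-benzoquinone (C1'–C6') whose C3' is joined through one methylene (C11) to C9 of a 4,4,8,9-tetramethyl-octal-5-ene (ring A: C1–C5 and C10; ring B: C5–C10). Three stereocentres stand side by side: C8 (CH–CH3), C9 (quaternary, bearing CH3 and C11) and the ring-fusion carbon C10 (CH). The two methyl groups are cis to each other and trans to H10, so C11 is cis to H10 (8S,9R,10S). The quinone is a vinylogous acid and a vinylogous amide and does not tolerate strong base, nucleophiles or reductants, so it has to appear last. The trisubstituted C5=C6 olefin is the second fragile element: under acid it can move toward C10 and erase that centre, and it can be hydrogenated. The real difficulty is the quaternary C9, flanked by two tertiary carbons and carrying a neopentyl arylmethyl group, in a ring B that keeps no functional group except the olefin. The key step uses the fact that C8 and C9 each adjoin a carbon that can temporarily be a carbonyl: C7 (allylic to C5=C6, hence an enone) and C11 (benzylic, hence an aryl ketone). C7–C8–C9–C11 is therefore a latent 1,4-diketone, and the C8–C9 bond of ring B is a bond between two enolate carbons. Only C10 has to be made beforehand, because C9 and C8 are set from it.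

## Logic of the disconnections

**26 ⇒ 24 + 25.** The C5'–N bond is cut. A vinylogous ester exchanges with a primary amine by addition–elimination, so the amine can be the last building block and the vinylogous amide never meets earlier reagents. This removes the side chain and leaves a methoxy quinone. The forward step must substitute at C5' only, which requires C2' to be masked as the hydroxyquinone anion.

**24 ⇒ 23 ⇒ 22.** The C2'–OH is traced back to a methyl ether and the two quinone carbonyls to aryl methyl ethers. A symmetric tetramethoxyphenyl ring is inert to bases, hydrides, radicals and nickel, and it comes from 11. The gain is that the quinone is absent from all work on ring B. The oxidation must stop at the para-quinone and spare C5=C6, and the hydrolysis must pick the methoxy group that is flanked by C11.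

**22 ⇒ 21 ⇒ 19 ⇒ 18.** The two C11–H bonds are traced back to the C11 carbonyl that acidified C9. The demand is a deoxygenation at a neopentyl benzylic carbon that avoids a cation, because a cation could rearrange or be trapped by C5=C6. A radical chain meets it.

**18 ⇒ 17 ⇒ 16.** The C7 methylene is traced back to the C7 ketone that acidified C8. The forward removal must leave the olefin at C5=C6 and must not depend on the hindered C11 carbonyl reacting.

**16 ⇒ 14 (through 15).** The C8–C9 bond is cut between two carbons of like polarity. This removes ring B, the quaternary centre and the C8 centre in one stroke and leaves a monocyclic ring A with a single stereocentre. The forward step must form both enolates without touching H10, and it must join them inside the molecule on the correct face of C9.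

**14 ⇒ 13 ⇒ 10 + 11.** The C11–C1' bond is cut. The aryl anion is available from 11 by lithiation, and C11 is then an aldehyde. The demand is that the aryl nucleophile choose the aldehyde over the enone carbonyl.

**10 ⇒ 9.** The C11 aldehyde is traced back to a vinyl group. The forward cleavage must distinguish a monosubstituted olefin from the conjugated trisubstituted one.

**9 ⇒ 8 ⇒ 5 + 6.** The enone is traced back by 1,3-oxygen transposition to a tertiary propargylic alcohol, and the C5–C6 bond is then cut. C5 is flanked by a quaternary and a tertiary carbon and accepts only a slim sp nucleophile. The transposition must give the (E) olefin and must not eliminate toward C10.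

**5 ⇒ 3 + 4 ⇒ 1.** The C9–C10 bond is cut to an enolate equivalent and a crotyl electrophile. Both pieces are simple. The forward step must bond at the substituted allyl terminus, fix C9 absolutely, and deliver C10 by diastereoselection backed by separation and recycling.

## Other disconnections considered

**Alternative 1:** The cut is C9–C10, made while a lactone C6–O bond breaks and C5=C6 forms. Lactone A2 holds C6, C7, C8, C9 and the carboxyl carbon in its ring. It would be enolised (LiN(i-Pr)2), O-silylated (t-BuMe2SiCl) and warmed, and the [3,3] shift would contract it to carbocycle A1.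
- **In favour:** the step is concerted and stereospecific, and it creates C9 and C10 together. The olefin lands at C5=C6 by the mechanism itself, so no C7 oxygen has to be removed, and C11 is already a methylene. On these two points it is better than the chosen plan, which spends five steps on deoxygenation.
- **Against:** the carboxyl group on C9 must still become the C9 methyl, which means at least three steps at a neopentyl quaternary carbon. The lactone ring forces a boat-like transition state with a fully substituted ketene acetal terminus and an olefin terminus next to the gem-dimethyl carbon, so rate and facial outcome are less secure. A2 needs controlled centres at C6 and C8, against one centre (C10) in 14.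
- **Comparison:** both plans form the bond to C9 intramolecularly in a six-membered array. A pericyclic shift is in principle more predictable than a radical–enolate coupling (equal or better), but the boat erodes that advantage here. The saving at C7 and C11 is roughly cancelled by the CO2H-to-CH3 conversion and the longer route to A2.

**Alternative 2:** The cuts are C9–C10 and C5=C6. An amine-catalysed (enamine-mediated) Michael addition of 1 through C10 to the β-carbon of A4 (which becomes C9), followed by aldol condensation of the methyl ketone onto C5, would give A3.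
- **In favour:** one step from two bulk chemicals builds ring B, the 5-en-7-one and C10. At the front this is much shorter than the seven steps to 14 (better). The chemistry is polar and well understood, and the C7 ketone allows C8 to be methylated.
- **Against:** C9 arrives tertiary. It becomes quaternary only after a relay to the cross-conjugated dienone A5 and conjugate addition of an arylmethyl nucleophile at a β,β-disubstituted neopentyl carbon. That addition is intermolecular and its face is decided by C10 alone. The aldol closure onto the carbonyl of hindered 1 should be slow, and enantiocontrol for such α-unsubstituted ketones is not assured.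
- **Comparison:** the C7 oxygen has to be removed exactly as in the chosen plan (equal). The quaternary centre is made between molecules here and within one molecule in the chosen plan. The relay (methylation, dehydrogenation, conjugate addition) gives back most of the early saving.

**Alternative 3:** The cut is C5'–C6' in the quinone. Heating A7 would open the four-membered ring, and the ketene carbon would close onto the alkyne terminus to give A6. A7 would come from A8 by two successive carbanion additions, first A9 and then an acetylide.
- **In favour:** the quinone appears at the right oxidation level with alkyl and methoxy groups placed by the cyclobutenone. No strong oxidant is used near C5=C6. For the quinone ring alone this is equal or better, and it is convergent.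
- **Against:** it leaves the real problem untouched. The whole decalin with C8, C9 and C10 must be made some other way and supplied as the neopentyl organolithium A9. A6 lacks the C5' nitrogen, so an oxidative amination and then hydrolysis of a methoxy group deactivated by the amino group are still needed.
- **Comparison:** the chosen plan buys all four arene oxygens with 11 and needs three closing steps (oxidation, hydrolysis, amination). Alternative 3 spends about four steps and its key step on the ring that needs least help.

Key step: step 8

**Remarks on the chemistry**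

- Numbering: C1–C11 as defined above and C1'–C6' for the arene/quinone; the same locants are used for all intermediates.
- Assumption: the (Ra,R,R) antipode of the phosphoramidite in step 2 is taken to be the one that gives (S) at C9; if it gives (R), the mirror-image ligand is used.
- Correction 1: a five-carbon alkynol such as pent-1-yn-3-ol cannot supply the C6–C7(=O)–C8H2–CH3 chain, because it would leave one carbon and one hydroxyl too many. The four-carbon alkyne 6 is the correct reagent.
- Correction 2: an iridium allylation catalyst fixes the allylic carbon C9 directly. C10 is the ketone α-carbon, follows only by diastereoselection, and stays epimerisable while C5 is a ketone. C9 is erased in step 8 and C10 carries all the stereochemical information, so C9 is used as a temporary resolving handle. C10-epimeric material is separated at 5 and recycled by base.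
- Improvement in sequence: the C5 ketone is consumed straight after the allylation (step 3), and the aryl ketone is made last. This avoids a 1,4-diketone with two epimerisable centres and avoids a chemoselective alkynylation.
- Improvement in step 4: 8 is a 1,6-enyne, so a π-acidic gold catalyst is avoided and the transposition is run through a vanadate ester.

## Route

Step 1
Reactants: 1 2,2-dimethylcyclohexan-1-one
Product: 3 [(6,6-dimethylcyclohex-1-en-1-yl)oxy]trimethylsilane, via lithium enolate 2 (not isolated)
Conditions: LiN(i-Pr)2, THF, −78 °C; Me3SiCl, −78 °C → rt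
Reagents that add atoms: chlorotrimethylsilane C[Si](C)(C)Cl
Why: Kinetic deprotonation at the only enolisable α-carbon (C10; C4 is quaternary) and O-silylation of the lithium enolate give a single enol ether.

Step 2
Reactants: 3 [(6,6-dimethylcyclohex-1-en-1-yl)oxy]trimethylsilane; 4 (E)-but-2-en-1-yl methyl carbonate
Product: 5 (6S)-6-[(2S)-but-3-en-2-yl]-2,2-dimethylcyclohexan-1-one
Conditions: [Ir(cod)Cl]2 (2 mol %), (Ra)-2,2'-binaphthol-derived N,N-bis[(R)-1-phenylethyl]phosphoramidite (4 mol %), CsF (0.4 equiv), ZnF2 (1.5 equiv), DME, 50 °C
Reagents that add atoms: none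
Why: Iridium-catalysed allylic alkylation of a ketone silyl enol ether: the monovalent iridium phosphoramidite complex ionises 4 to a π-crotyl intermediate that the fluoride-activated enolate attacks at the methyl-bearing terminus, the catalyst fixing C9 as (S). C10 is formed in the same event by substrate diastereoselection; C10-epimeric material is removed by chromatography and recycled by base-induced epimerisation, which cannot touch the non-acidic C9 centre, so 5 carries (S)-C10 with the enantiopurity set by the catalyst.

Step 3
Reactants: 5 (6S)-6-[(2S)-but-3-en-2-yl]-2,2-dimethylcyclohexan-1-one; 6 but-1-yne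
Product: 8 (6S)-1-(but-1-yn-1-yl)-6-[(2S)-but-3-en-2-yl]-2,2-dimethylcyclohexan-1-ol (C1 epimers), via lithium butynide 7 (not isolated)
Conditions: 6, n-BuLi, THF, −78 °C; then 5, −78 → 0 °C; aq NH4Cl
Reagents that add atoms: none
Why: 1,2-Addition of a lithium acetylide, a slim and weakly basic sp nucleophile, to a ketone flanked by a quaternary and a tertiary carbon; the new carbinol centre is destroyed in step 4, and converting the ketone at once ends the acidity of H10.

Step 4
Reactants: 8 (6S)-1-(but-1-yn-1-yl)-6-[(2S)-but-3-en-2-yl]-2,2-dimethylcyclohexan-1-ol (C1 epimers)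
Product: 9 (1E)-1-[(6S)-6-[(2S)-but-3-en-2-yl]-2,2-dimethylcyclohexylidene]butan-2-one
Conditions: VO(OSiPh3)3 (5 mol %), Ph3SiOH (10 mol %), xylene, 130 °C
Reagents that add atoms: none
Why: Meyer–Schuster rearrangement through a vanadate ester: a [3,3] shift of the propargyl ester of pentavalent vanadium gives an allenyl vanadate that is released as the enone, with no free C5 cation and no π-acid to engage the 1,6-enyne. Protonation of the allenol places C7 on the C10 side, away from the gem-dimethyl carbon C4, giving the less strained (E) isomer.

Step 5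
Reactants: 9 (1E)-1-[(6S)-6-[(2S)-but-3-en-2-yl]-2,2-dimethylcyclohexylidene]butan-2-one
Product: 10 (2R)-2-[(1S,2E)-3,3-dimethyl-2-(2-oxobutylidene)cyclohexyl]propanal
Conditions: OsO4 (2 mol %), NaIO4 (4 equiv), 2,6-lutidine, dioxane–H2O, rt
Reagents that add atoms: osmium tetroxide O=[Os](=O)(=O)=O (catalytic oxygen carrier); sodium periodate [Na+].[O-]I(=O)(=O)=O (terminal oxidant)
Why: Lemieux–Johnson cleavage: OsO4 dihydroxylates the unhindered, electron-rich monosubstituted olefin much faster than the electron-poor trisubstituted enone olefin, and NaIO4 cleaves the diol and returns osmium to its octavalent state. Epimerisation at C9, now α to the aldehyde, would be without consequence.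

Step 6
Reactants: 10 (2R)-2-[(1S,2E)-3,3-dimethyl-2-(2-oxobutylidene)cyclohexyl]propanal; 11 1,2,4,5-tetramethoxybenzene
Product: 13 (1E)-1-[(6S)-6-[(2R)-1-hydroxy-1-(2,3,5,6-tetramethoxyphenyl)propan-2-yl]-2,2-dimethylcyclohexylidene]butan-2-one (carbinol epimers), via aryllithium 12 (not isolated)
Conditions: 11, n-BuLi, THF, 0 °C → rt; then 10, −78 °C; AcOH quench at −78 °C
Reagents that add atoms: none
Why: Directed ortho-lithiation of 11 (each ring hydrogen lies between two methoxy groups) gives 12, which adds to the aldehyde at −78 °C faster than to the conjugated β,β-disubstituted ketone; the cold acidic quench keeps the alkoxide from adding to the enone. The carbinol configuration is irrelevant.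

Step 7
Reactants: 13 (1E)-1-[(6S)-6-[(2R)-1-hydroxy-1-(2,3,5,6-tetramethoxyphenyl)propan-2-yl]-2,2-dimethylcyclohexylidene]butan-2-one (carbinol epimers)
Product: 14 (1E)-1-[(6S)-2,2-dimethyl-6-[(2R)-1-oxo-1-(2,3,5,6-tetramethoxyphenyl)propan-2-yl]cyclohexylidene]butan-2-one
Conditions: 1,1,1-triacetoxy-1,2-benziodoxol-3(1H)-one, NaHCO3, CH2Cl2, 0 °C → rt
Reagents that add atoms: none
Why: Oxidation of a secondary benzylic alcohol by a hypervalent iodine reagent under buffered, non-enolising conditions; the enone and the electron-rich arene are inert.

Step 8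
Reactants: 14 (1E)-1-[(6S)-2,2-dimethyl-6-[(2R)-1-oxo-1-(2,3,5,6-tetramethoxyphenyl)propan-2-yl]cyclohexylidene]butan-2-one
Product: 16 (3R,4S,4aR)-3,4,8,8-tetramethyl-4-(2,3,5,6-tetramethoxybenzoyl)-4,4a,5,6,7,8-hexahydronaphthalen-2(3H)-one, via dilithium bis-enolate 15 (not isolated)
Conditions: LiN(i-Pr)2 (2.3 equiv), THF, −78 → −40 °C; then Fe(acac)3 (2.3 equiv), THF, high dilution, −78 °C → rt
Reagents that add atoms: none
Why: Two equivalents of LiN(i-Pr)2 remove the two kinetically accessible α-protons, H8 of the ethyl ketone (giving the cross-conjugated dienolate) and H9 of the aryl ketone, while H10 is spared because allylic 1,3-strain with C7 holds it close to the enone plane, orthogonal to the π system. Fe(acac)3 oxidises one enolate by single-electron transfer to an α-keto radical that adds to the carbon of the second enolate, and a second one-electron oxidation of the resulting ketyl gives the diketone; intramolecular oxidative coupling of a ketone bis-enolate to a cyclic 1,4-diketone is the closest known reaction type. Ring B closes as a six-membered ring, 6-exo-trig with respect to the C9=C11 enolate (6-endo with respect to the C7=C8 enolate), and the (E) geometry of C5=C6 holds C7 on the C10 side so that the two enolate carbons lie within bonding distance. C9 is controlled by C10: allylic 1,3-strain places H10 in the plane of the C9 enolate, the tether reaches only the face that carries C5, and bonding there leaves C11 cis to H10 and the C9 methyl trans to it. C8 is controlled by the (Z)-enolate geometry expected for an ethyl alkenyl ketone, which puts its methyl group equatorial in the new ring, and because C8 stays α to the C7 carbonyl it can still be corrected by kinetic axial protonation of the C7 enolate anti to the axial C9 methyl. The step needs C–C rather than C–O coupling and intra- rather than intermolecular coupling; the first is inherent to α-keto radicals and the second is secured by high dilution and slow mixing with the oxidant. The C9 centre of 14 vanishes on enolisation, so any epimerisation at C9 in steps 5–7 is immaterial.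

Step 9
Reactants: 16 (3R,4S,4aR)-3,4,8,8-tetramethyl-4-(2,3,5,6-tetramethoxybenzoyl)-4,4a,5,6,7,8-hexahydronaphthalen-2(3H)-one
Product: 17 spiro-1,3-dithiolane at C7 of 16 (8R,9S,10R)
Conditions: HS(CH2)2SH (3 equiv), BF3·OEt2, CH2Cl2, 0 °C → rt
Reagents that add atoms: ethane-1,2-dithiol SCCS
Why: Lewis-acid-catalysed dithioketalisation; conjugated ketones give dithiolanes without migration of the double bond, and the aryl ketone, flanked by a quaternary carbon and two ortho methoxy groups, is too hindered to react.

Step 10
Reactants: 17 spiro-1,3-dithiolane at C7 of 16 (8R,9S,10R)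
Product: 18 (2,3,5,6-tetramethoxyphenyl)[(1R,2S,8aR)-1,2,5,5-tetramethyl-1,2,3,5,6,7,8,8a-octahydronaphthalen-1-yl]methanone
Conditions: Raney nickel (W-2, deactivated by brief reflux in acetone), EtOH, rt → 60 °C
Reagents that add atoms: none
Why: Raney nickel desulfurisation replaces both C–S bonds by C–H; with deactivated nickel, allylic dithiolanes of cyclohexenones are reduced to the olefin with the double bond kept in place. Partial reduction of the C11 ketone would be harmless because the alcohol is the next intermediate.

Step 11
Reactants: 18 (2,3,5,6-tetramethoxyphenyl)[(1R,2S,8aR)-1,2,5,5-tetramethyl-1,2,3,5,6,7,8,8a-octahydronaphthalen-1-yl]methanone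
Product: 19 (2,3,5,6-tetramethoxyphenyl)[(1R,2S,8aR)-1,2,5,5-tetramethyl-1,2,3,5,6,7,8,8a-octahydronaphthalen-1-yl]methanol (carbinol epimers)
Conditions: LiAlH4, THF, 0 °C → reflux; aqueous NaOH work-up
Reagents that add atoms: none
Why: Hydride reduction of the hindered aryl ketone; the small AlH4− ion reaches a carbonyl that carbon nucleophiles cannot, and either carbinol epimer serves.

Step 12
Reactants: 19 (2,3,5,6-tetramethoxyphenyl)[(1R,2S,8aR)-1,2,5,5-tetramethyl-1,2,3,5,6,7,8,8a-octahydronaphthalen-1-yl]methanol (carbinol epimers)
Product: 21 O-{(2,3,5,6-tetramethoxyphenyl)[(1R,2S,8aR)-1,2,5,5-tetramethyl-1,2,3,5,6,7,8,8a-octahydronaphthalen-1-yl]methyl} S-methyl carbonodithioate, via sodium xanthate 20 (not isolated)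
Conditions: NaN(SiMe3)2, THF, −78 °C; CS2, −78 → 0 °C; MeI, 0 °C → rt
Reagents that add atoms: carbon disulfide S=C=S; iodomethane CI
Why: Xanthate formation, the first half of the Barton–McCombie deoxygenation: the deprotonated alcohol adds to CS2 and the dithiocarbonate salt is S-methylated.

Step 13
Reactants: 21 O-{(2,3,5,6-tetramethoxyphenyl)[(1R,2S,8aR)-1,2,5,5-tetramethyl-1,2,3,5,6,7,8,8a-octahydronaphthalen-1-yl]methyl} S-methyl carbonodithioate
Product: 22 3-{[(1R,2S,8aS)-1,2,5,5-tetramethyl-1,2,3,5,6,7,8,8a-octahydronaphthalen-1-yl]methyl}-1,2,4,5-tetramethoxybenzene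
Conditions: Bu3SnH, AIBN (cat.), toluene, 110 °C
Reagents that add atoms: none
Why: Barton–McCombie deoxygenation: the stannyl radical adds to C=S, β-scission releases the benzylic C11 radical, and this takes hydrogen from Bu3SnH. A radical at C11 does not rearrange and can reach C5=C6 only by disfavoured 4-exo or 5-endo closure, and Chugaev elimination is impossible because C9 bears no hydrogen.

Step 14
Reactants: 22 3-{[(1R,2S,8aS)-1,2,5,5-tetramethyl-1,2,3,5,6,7,8,8a-octahydronaphthalen-1-yl]methyl}-1,2,4,5-tetramethoxybenzene
Product: 23 2,5-dimethoxy-3-{[(1R,2S,8aS)-1,2,5,5-tetramethyl-1,2,3,5,6,7,8,8a-octahydronaphthalen-1-yl]methyl}cyclohexa-2,5-diene-1,4-dione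
Conditions: (NH4)2Ce(NO3)6 (2.5 equiv), MeCN–H2O, 0 °C
Reagents that add atoms: water O
Why: Oxidative demethylation of a 1,4-dimethoxyarene by two one-electron oxidations with tetravalent cerium and attack of water; either para pair of methoxy groups gives the same 2,5-dimethoxy-1,4-benzoquinone because the arene is symmetric about the C1'–C4' axis. The isolated trisubstituted olefin should not be oxidised at 0 °C.

Step 15
Reactants: 23 2,5-dimethoxy-3-{[(1R,2S,8aS)-1,2,5,5-tetramethyl-1,2,3,5,6,7,8,8a-octahydronaphthalen-1-yl]methyl}cyclohexa-2,5-diene-1,4-dione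
Product: 24 2-hydroxy-5-methoxy-3-{[(1R,2S,8aS)-1,2,5,5-tetramethyl-1,2,3,5,6,7,8,8a-octahydronaphthalen-1-yl]methyl}cyclohexa-2,5-diene-1,4-dione
Conditions: KOH, MeOH–H2O, rt; then 1 M HCl
Reagents that add atoms: potassium hydroxide [K+].[OH-]
Why: Addition–elimination of hydroxide on a vinylogous ester: the C2' methoxy group, pushed out of the ring plane by the neighbouring C11 substituent, is the weaker donor and its carbon the better acceptor, and the hydroxyquinone anion that forms resists a second substitution.

Step 16
Reactants: 24 2-hydroxy-5-methoxy-3-{[(1R,2S,8aS)-1,2,5,5-tetramethyl-1,2,3,5,6,7,8,8a-octahydronaphthalen-1-yl]methyl}cyclohexa-2,5-diene-1,4-dione; 25 3-methylbutan-1-amine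
Product: 26 nakijiquinone M
Conditions: 25 (3 equiv), NaHCO3, EtOH, rt → 40 °C
Reagents that add atoms: none
Why: Addition–elimination of the primary amine at C5' of the remaining vinylogous ester gives the vinylogous amide; under bicarbonate buffering C2' is masked as the hydroxyquinone anion, so only the C5' methoxy group is exchanged.

## Compound list

1 | 2,2-dimethylcyclohexan-1-one | CC1(C)CCCCC1=O | starting material
2 | lithium 6,6-dimethylcyclohex-1-en-1-olate | [Li]OC1=CCCCC1(C)C | intermediate (not isolated)
3 | [(6,6-dimethylcyclohex-1-en-1-yl)oxy]trimethylsilane | C[Si](C)(C)OC1=CCCCC1(C)C | intermediate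
4 | (E)-but-2-en-1-yl methyl carbonate | COC(=O)OC/C=C/C | starting material
5 | (6S)-6-[(2S)-but-3-en-2-yl]-2,2-dimethylcyclohexan-1-one | O=C1C(C)(C)CCC[C@H]1[C@@H](C)C=C | intermediate
6 | but-1-yne | CCC#C | starting material
7 | lithium but-1-yn-1-ide | [Li]C#CCC | intermediate (not isolated)
8 | (6S)-1-(but-1-yn-1-yl)-6-[(2S)-but-3-en-2-yl]-2,2-dimethylcyclohexan-1-ol (C1 epimers, configuration inconsequential) | CCC#CC1(O)C(C)(C)CCC[C@H]1[C@@H](C)C=C | intermediate
9 | (1E)-1-[(6S)-6-[(2S)-but-3-en-2-yl]-2,2-dimethylcyclohexylidene]butan-2-one | CCC(=O)/C=C1/C(C)(C)CCC[C@H]1[C@@H](C)C=C | intermediate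
10 | (2R)-2-[(1S,2E)-3,3-dimethyl-2-(2-oxobutylidene)cyclohexyl]propanal | CCC(=O)/C=C1/C(C)(C)CCC[C@H]1[C@@H](C)C=O | intermediate
11 | 1,2,4,5-tetramethoxybenzene | COc1cc(OC)c(OC)cc1OC | starting material
12 | (2,3,5,6-tetramethoxyphenyl)lithium | [Li]c1c(OC)c(OC)cc(OC)c1OC | intermediate (not isolated)
13 | (1E)-1-[(6S)-6-[(2R)-1-hydroxy-1-(2,3,5,6-tetramethoxyphenyl)propan-2-yl]-2,2-dimethylcyclohexylidene]butan-2-one (carbinol epimers) | CCC(=O)/C=C1/C(C)(C)CCC[C@H]1[C@@H](C)C(O)c1c(OC)c(OC)cc(OC)c1OC | intermediate
14 | (1E)-1-[(6S)-2,2-dimethyl-6-[(2R)-1-oxo-1-(2,3,5,6-tetramethoxyphenyl)propan-2-yl]cyclohexylidene]butan-2-one (key-step precursor) | CCC(=O)/C=C1/C(C)(C)CCC[C@H]1[C@@H](C)C(=O)c1c(OC)c(OC)cc(OC)c1OC | intermediate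
15 | dilithium bis-enolate of 14 (C7=C8 enolate of the ethyl ketone and C9=C11 enolate of the aryl ketone; C10 R) | [Li]OC(=CC)/C=C1/C(C)(C)CCC[C@H]1C(C)=C(O[Li])c1c(OC)c(OC)cc(OC)c1OC | intermediate (not isolated)
16 | (3R,4S,4aR)-3,4,8,8-tetramethyl-4-(2,3,5,6-tetramethoxybenzoyl)-4,4a,5,6,7,8-hexahydronaphthalen-2(3H)-one (8R,9S,10R; key-step product) | COc1cc(OC)c(OC)c(C(=O)[C@@]2(C)[C@@H]3CCCC(C)(C)C3=CC(=O)[C@@H]2C)c1OC | intermediate
17 | 16 with the C7 carbonyl replaced by a spiro-1,3-dithiolane (8R,9S,10R) | COc1cc(OC)c(OC)c(C(=O)[C@@]2(C)[C@@H]3CCCC(C)(C)C3=CC4(SCCS4)[C@@H]2C)c1OC | intermediate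
18 | (2,3,5,6-tetramethoxyphenyl)[(1R,2S,8aR)-1,2,5,5-tetramethyl-1,2,3,5,6,7,8,8a-octahydronaphthalen-1-yl]methanone | COc1cc(OC)c(OC)c(C(=O)[C@@]2(C)[C@@H]3CCCC(C)(C)C3=CC[C@@H]2C)c1OC | intermediate
19 | (2,3,5,6-tetramethoxyphenyl)[(1R,2S,8aR)-1,2,5,5-tetramethyl-1,2,3,5,6,7,8,8a-octahydronaphthalen-1-yl]methanol (carbinol epimers) | COc1cc(OC)c(OC)c(C(O)[C@@]2(C)[C@@H]3CCCC(C)(C)C3=CC[C@@H]2C)c1OC | intermediate
20 | sodium O-{(2,3,5,6-tetramethoxyphenyl)[(1R,2S,8aR)-1,2,5,5-tetramethyl-1,2,3,5,6,7,8,8a-octahydronaphthalen-1-yl]methyl} carbonodithioate | COc1cc(OC)c(OC)c(C(OC(=S)[S-])[C@@]2(C)[C@@H]3CCCC(C)(C)C3=CC[C@@H]2C)c1OC.[Na+] | intermediate (not isolated)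
21 | O-{(2,3,5,6-tetramethoxyphenyl)[(1R,2S,8aR)-1,2,5,5-tetramethyl-1,2,3,5,6,7,8,8a-octahydronaphthalen-1-yl]methyl} S-methyl carbonodithioate | COc1cc(OC)c(OC)c(C(OC(=S)SC)[C@@]2(C)[C@@H]3CCCC(C)(C)C3=CC[C@@H]2C)c1OC | intermediate
22 | 3-{[(1R,2S,8aS)-1,2,5,5-tetramethyl-1,2,3,5,6,7,8,8a-octahydronaphthalen-1-yl]methyl}-1,2,4,5-tetramethoxybenzene | COc1cc(OC)c(OC)c(C[C@@]2(C)[C@@H]3CCCC(C)(C)C3=CC[C@@H]2C)c1OC | intermediate
23 | 2,5-dimethoxy-3-{[(1R,2S,8aS)-1,2,5,5-tetramethyl-1,2,3,5,6,7,8,8a-octahydronaphthalen-1-yl]methyl}cyclohexa-2,5-diene-1,4-dione | COC1=CC(=O)C(OC)=C(C[C@@]2(C)[C@@H]3CCCC(C)(C)C3=CC[C@@H]2C)C1=O | intermediate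
24 | 2-hydroxy-5-methoxy-3-{[(1R,2S,8aS)-1,2,5,5-tetramethyl-1,2,3,5,6,7,8,8a-octahydronaphthalen-1-yl]methyl}cyclohexa-2,5-diene-1,4-dione | COC1=CC(=O)C(O)=C(C[C@@]2(C)[C@@H]3CCCC(C)(C)C3=CC[C@@H]2C)C1=O | intermediate
25 | 3-methylbutan-1-amine | CC(C)CCN | starting material
26 | nakijiquinone M, 2-hydroxy-5-[(3-methylbutyl)amino]-3-{[(1R,2S,8aS)-1,2,5,5-tetramethyl-1,2,3,5,6,7,8,8a-octahydronaphthalen-1-yl]methyl}cyclohexa-2,5-diene-1,4-dione | CC(C)CCNC1=CC(=O)C(O)=C(C[C@@]2(C)[C@@H]3CCCC(C)(C)C3=CC[C@@H]2C)C1=O | target

## Step count and least certain steps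

Total step count: 16. Longest linear sequence: 16 steps (1 → 26); 4, 6, 11 and 25 enter as purchased reagents.

**Step 8 (key step).**
- **Risk:** coupling between two molecules, or return of the α-keto radical to the ketone by hydrogen abstraction before the congested C8–C9 bond can form. The C9 terminus is fully substituted and the aryl ketone enolate is slow to form at the tertiary C9–H.
- **Fallback (from 14, back at 16):** a two-electron alkylation replaces the one-electron coupling. Kinetic mono-enolisation at the unhindered C8 methylene (LiN(i-Pr)2, one equivalent, Me3SiCl, THF, −78 °C) should give the C7 trimethylsilyl dienol ether F1. N-Bromosuccinimide (THF, −78 °C) would convert it into the C8 bromo enone F2. KOt-Bu in t-BuOH–THF then generates the C9 enolate reversibly, and it displaces bromide in a 6-exo-tet alkylation to give 16.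

**Step 2.**
- **Risk:** a low branched-to-linear ratio with the small crotyl unit and a hard enolate, and incomplete face selectivity at the enolate carbon. The catalyst controls only the allyl carbon.
- **Fallback (from 1 through 2, back at 5):** a stereospecific substitution replaces the enantioselective one. Enolate 2 is transmetallated with CuI to the monovalent copper enolate F3. It is alkylated with (2S)-but-3-en-2-yl methyl carbonate F4 (made from commercial (S)-but-3-en-2-ol and methyl chloroformate) under RhCl(PPh3)3/P(OMe)3 catalysis. This allylation occurs at the substituted terminus with net retention, so regiochemistry and the C9 configuration come from the reagent. C10 is secured as before by separation and base-mediated recycling.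

**Step 4.**
- **Risk:** dehydration toward C10 (the Rupe pathway) or slow formation of the vanadate ester at the congested carbinol. Prolonged heating could also trigger a [3,3] shift of the 1,5-diene present in 9.
- **Fallback (from 8, back at 9):** an oxidative allylic transposition at room temperature. LiAlH4 (THF, reflux) should reduce the propargylic alcohol by hydroxyl-directed trans-hydroalumination to the (E)-allylic alcohol F5. Pyridinium chlorochromate, C5H5NH[CrO3Cl], in CH2Cl2 would then effect the Babler–Dauben 1,3-transposition of the tertiary allylic alcohol to 9.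

**Step 6.**
- **Risk:** competing 1,2-addition to the enone carbonyl or proton abstraction. An aryllithium distinguishes aldehyde from ketone only by rate, and the aldehyde is α-branched.
- **Fallback (from 10, back at 13):** a chromium-mediated addition that is selective for aldehydes. Aryllithium 12 is quenched with I2 to give 3-iodo-1,2,4,5-tetramethoxybenzene F6. F6 and 10 are then coupled with CrCl2 (excess) and NiCl2 (catalytic) in DMF (Nozaki–Hiyama–Kishi reaction), since arylchromium reagents leave ketones and enones untouched.

**Step 10.**
- **Risk:** hydrogenation or migration of the C5=C6 double bond on the hydrogen-laden nickel surface. The olefin is allylic to the carbon being desulfurised.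
- **Fallback (from 16, back at 22):** a double radical deoxygenation that bypasses 17–21. LiAlH4 should reduce both carbonyl groups to diol F7. NaH, CS2 and MeI would give the bis-xanthate F8. Bu3SnH/AIBN then removes both oxygens, and the C5–C6–C7 allyl radical should take hydrogen at the less hindered C7 terminus, which keeps the olefin at C5=C6.

## Further compounds

F1 | step 8 | (2R)-2-[(1S,2E)-3,3-dimethyl-2-[2-(trimethylsilyloxy)but-2-en-1-ylidene]cyclohexyl]-1-(2,3,5,6-tetramethoxyphenyl)propan-1-one | CC=C(O[Si](C)(C)C)/C=C1/C(C)(C)CCC[C@H]1[C@@H](C)C(=O)c1c(OC)c(OC)cc(OC)c1OC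
F2 | step 8 | (2R)-2-[(1S,2E)-2-(3-bromo-2-oxobutylidene)-3,3-dimethylcyclohexyl]-1-(2,3,5,6-tetramethoxyphenyl)propan-1-one (C8 epimers) | CC(Br)C(=O)/C=C1/C(C)(C)CCC[C@H]1[C@@H](C)C(=O)c1c(OC)c(OC)cc(OC)c1OC
F3 | step 2 | copper 6,6-dimethylcyclohex-1-en-1-olate (monovalent copper enolate) | [Cu]OC1=CCCCC1(C)C
F4 | step 2 | (2S)-but-3-en-2-yl methyl carbonate | C[C@H](OC(=O)OC)C=C
F5 | step 4 | (6S)-1-[(1E)-but-1-en-1-yl]-6-[(2S)-but-3-en-2-yl]-2,2-dimethylcyclohexan-1-ol (C1 epimers) | CC/C=C/C1(O)C(C)(C)CCC[C@H]1[C@@H](C)C=C
F6 | step 6 | 3-iodo-1,2,4,5-tetramethoxybenzene | COc1cc(OC)c(OC)c(I)c1OC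
F7 | step 10 | 7,11-diol from 16 (ring stereocentres as in 16, both carbinol centres uncontrolled) | COc1cc(OC)c(OC)c(C(O)[C@@]2(C)[C@@H]3CCCC(C)(C)C3=CC(O)[C@@H]2C)c1OC
F8 | step 10 | bis(S-methyl dithiocarbonate) of F7 | COc1cc(OC)c(OC)c(C(OC(=S)SC)[C@@]2(C)[C@@H]3CCCC(C)(C)C3=CC(OC(=S)SC)[C@@H]2C)c1OC
A1 | alternative 1 | (1S,2S,8aR)-2,5,5-trimethyl-1-[(2,3,5,6-tetramethoxyphenyl)methyl]-1,2,3,5,6,7,8,8a-octahydronaphthalene-1-carboxylic acid | COc1cc(OC)c(OC)c(C[C@@]2(C(=O)O)[C@@H]3CCCC(C)(C)C3=CC[C@@H]2C)c1OC
A2 | alternative 1 | (4S)-6-(6,6-dimethylcyclohex-1-en-1-yl)-4-methyl-3-[(2,3,5,6-tetramethoxyphenyl)methyl]oxan-2-one (C3 either epimer; C6 to be matched to the boat transition state) | O=C1OC(C2=CCCCC2(C)C)C[C@H](C)C1Cc1c(OC)c(OC)cc(OC)c1OC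
A3 | alternative 2 | (4S,4aS)-4,8,8-trimethyl-4,4a,5,6,7,8-hexahydronaphthalen-2(3H)-one | C[C@H]1CC(=O)C=C2C(C)(C)CCC[C@@H]12
A4 | alternative 2 | (3E)-pent-3-en-2-one | CC(=O)/C=C/C
A5 | alternative 2 | (4aS)-3,4,8,8-tetramethyl-5,6,7,8-tetrahydronaphthalen-2(4aH)-one | CC1=C(C)[C@@H]2CCCC(C)(C)C2=CC1=O
A6 | alternative 3 | 2-methoxy-3-{[(1R,2S,8aS)-1,2,5,5-tetramethyl-1,2,3,5,6,7,8,8a-octahydronaphthalen-1-yl]methyl}cyclohexa-2,5-diene-1,4-dione | O=C1C=CC(=O)C(OC)=C1C[C@@]2(C)[C@@H]3CCCC(C)(C)C3=CC[C@@H]2C
A7 | alternative 3 | 4-ethynyl-4-hydroxy-3-methoxy-2-{[(1R,2S,8aS)-1,2,5,5-tetramethyl-1,2,3,5,6,7,8,8a-octahydronaphthalen-1-yl]methyl}cyclobut-2-en-1-one (C4 epimers) | O=C1C(C[C@@]2(C)[C@@H]3CCCC(C)(C)C3=CC[C@@H]2C)=C(OC)C1(O)C#C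
A8 | alternative 3 | 3,4-dimethoxycyclobut-3-ene-1,2-dione | COC1=C(OC)C(=O)C1=O
A9 | alternative 3 | {[(1R,2S,8aS)-1,2,5,5-tetramethyl-1,2,3,5,6,7,8,8a-octahydronaphthalen-1-yl]methyl}lithium | [Li]C[C@@]2(C)[C@@H]3CCCC(C)(C)C3=CC[C@@H]2C
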